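- If you want the share of D at 80 min, no reading reaches that time, since the earliest stands at 0.417 d, so the estimate has to run by hand from the two earlier runs.

| flask | Z | E | X | remark | time |
|---|---|---|---|---|---|
| epsilon | 20 mM | 1.8 equiv | 1.8 equiv | run made earlier |  |
| gamma | 20 mM | 2.9 equiv | 1.8 equiv | run made earlier |  |
| flask | 20 mM | 1.30 equiv | 1.80 equiv |  | 10 d |

| run | time / d | D / % | L / % | Z / % |
|---|---|---|---|---|
| epsilon | 0.500 | 3 | 6 | 92 |
| epsilon | 0.833 | 1 | 10 | 85 |
| epsilon | 1.25 | 2 | 16 | 80 |
| epsilon | 2.00 | 5 | 26 | 73 |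
| epsilon | 4.00 | 1 | 44 | 52 |
| epsilon | 6.00 | 2 | 52 | 37 |
| gamma | 0.417 | 4 | 3 | 90 |
| gamma | 1.25 | 3 | 17 | 79 |
| gamma | 2.00 | 3 | 25 | 71 |
| gamma | 3.00 | 1 | 35 | 63 |
| gamma | 5.00 | 2 | 49 | 44 |
| gamma | 6.00 | 0 | 52 | 43 |

(readings scatter by 1.5 percentage points)

- share of D in D plus L at 80 min
- share of D in D plus L at 10 d
- which of D and L there is more of at 10 d

- Start with the amounts. The epsilon run keeps 37 % of its Z at 6.00 d, which reads as a first-order constant of 0.166 d⁻¹. By 80 min about 0.922 % of Z has therefore reacted, against a scatter of 1.5 percentage points, so carry a ratio, not an amount.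
- The first D-to-L reading is 0.500 in epsilon, with 1.8 equiv of E at 0.500 d, and 1.33 in gamma, with 2.9 equiv of E at 0.417 d. Both are ratios of small, scattered readings, so I take D and L as competing products only as a working guess.
- Define the selectivity factor as early D over L, divided by charged E over X. Epsilon gives 0.500, gamma gives 0.828, and their mean is 0.664.
- For this flask, the factor times its E over X gives a share of D of 32.4 %. The two runs singly give 26.5 % and 37.4 %, and I carry that gap as the width of the estimate.
- The weak link is X, which was never varied. The flask holds X at 1.80 equiv, as both runs did, so this share does not rest on the untested way the factor scales with X.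
- Late on, epsilon reads D 2 % against L 52 % at 6.00 d, a share of 3.70 %, so I commit to L ahead at 10 d with a share of D below that.
- The forecast differs from this reckoning at the early time: it gives 85 % at 80 min, saying “D dominates, though this is an extrapolation”, then 2 % at 10 d, with L ahead.
- The flask gives 27.4 % at 80 min and 2.40 % at 10 d.

    Z ⇌ J (K = 0.00130, k = 1.30 × 10⁻⁵ s⁻¹)
    E + J → D (k = 0.0280 M⁻¹ s⁻¹)
    X + J → L (k = 0.0470 M⁻¹ s⁻¹)
    2 E → G (k = 0.00110 M⁻¹ s⁻¹)
    Z + D → Q (k = 1.30 × 10⁻⁴ M⁻¹ s⁻¹)

- Against the 32.4 % reckoned from the selectivity factor, the flask stands at 27.4 %, and at 10 d it holds L 68.2 % beside D 1.68 %. Now put the factor to a flask where X does change: with 4.50 equiv of X and the other charges held, 0.664 gives a share of D of 16.1 %, and at 80 min that neighbour flask gives 13.1 %.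

The numbers in the tables are simulated with constants of no real substance.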